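## The problem

Psiadiarabicin 14 is a flavone in which the γ-pyrone ring C is fused to the benzo ring A and joined through C2–C1' to ring B; ring A carries 5-OH, 6-OMe and 7-OMe, and ring B carries 2'-OMe, 3'-OH, 4'-OMe and 5'-OMe. Seven oxygen substituents must be placed, and exactly two of them, O5 and O3', must end as free hydroxyls. There is no stereocentre and no stereogenic double bond in 14, so every control problem is positional and no centre can steer another. Both hydroxyls lie between oxygenated neighbours (O5 between the C4 carbonyl and 6-OMe, O3' between 2'-OMe and 4'-OMe), so freeing either by ether cleavage would compete with cleavage of the flanking methyl ethers. Ring B is a 1,2,3,4-tetraoxygenated benzene with the free phenol in an inner position, and no common building block offers this pattern with a carbon handle at C1'. The molecule is electron-rich: the para-related methoxy groups at C2' and C5' can be oxidised to a quinone, the phenols are oxidisable, and the γ-pyrone opens under hot aqueous KOH. The enabling feature is that C5–H of a 5-unsubstituted 6,7-dimethoxyflavone lies peri to the C4 carbonyl oxygen, so a metal held at that oxygen reaches C5, and only C5, through a five-membered metallacycle, and O5 can be introduced last and directly as a hydroxyl.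

## Retrosynthesis

**14 from 13.** The last cut is the acyl C–O bond of an acetate on O3'. The acetate is the group that protects ring B during the oxidation before it, and it leaves by mild base-catalysed methanolysis that the pyrone and the chelated 5-OH tolerate. A benzyl or methyl ether at O3' would need hydrogenolysis or a Lewis acid at the end and would not lower the electron density of ring B.

**13 from 11.** The C5–O bond is cut, giving the 5-unsubstituted flavone 11. The neighbouring options are to carry a 5-methoxy group and cleave it with a Lewis acid, or to start from a tetraoxygenated ring A ketone. The first competes with the inner 6-OMe and with the methoxy groups beside O3'. The second still ends in the same demethylation. The C–H cut needs neither: ring A of 11 has only two oxygens, and both are already the methyl ethers of the target. The forward reaction must oxidise one C–H bond of a molecule with two electron-rich rings and must not touch ring B. For this reason O3' is an ester, and the ester has no ortho C–H that could direct a second metalation.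

**11 from 10.** Only the acetyl group is removed. The free phenol 10 is the form that survives flavone assembly under basic and hot oxidative conditions. The acetate is put on immediately before the oxidation.

**10 from 9, and 9 from 7 and 6.** The O1–C2 bond and the C2=C3 unsaturation are traced to the 2'-hydroxychalcone 9, and the C2–C3 bond of 9 to an aldol condensation of ketone 7 with aldehyde 6. This is preferred over a diketone rearrangement route, which would need the ring B acid chloride and a strong base that would move the acetyl group. It is also preferred over an aryloxycinnamate acylation route, which needs an arylpropiolate and several more steps. Ketone 7 is a catalogue compound with the 6,7-dimethoxy pattern already in place, so the whole of ring A is bought. The condensation has only to tolerate cleavage of the acetate of 6 by KOH, which is harmless because the liberated phenoxide 8 is meta to the formyl group.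

**6 from 5, and 5 from 4.** The aryl–CHO bond is cut. In phenol 4 the only free positions are C4 and C5, and the hydroxyl would send an electrophile to C4, para to itself, which is the wrong carbon. Acetylation to 5 demotes that oxygen to a weak donor. C5 is then ortho to 6-OMe and para to 2-OMe, whereas C4 has one ortho methoxy group and only the acetoxy group para, so C5 should be the more nucleophilic site. The forward step must be a formylation strong enough for a ring bearing an ester and mild enough to leave the ester in place.

**4 from 1.** The C–O bond of the phenol is cut back to 1,2,4-trimethoxybenzene 1. Its C3–H sits between two methoxy groups and is the kinetically most acidic position. Lithiation, borylation and oxidation should therefore place the hydroxyl exactly in the inner position that ring B requires. Electrophilic chemistry on 1 would not reach C3, since it goes to C5.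

## Roads not taken

Alternative 1: Dötz benzannulation of ring B. The cut removes three bonds of ring B (C5'–C6', C1'–C2', C2'–C3'). Forward, the alkyne 2-ethynyl-5,6,7-trimethoxy-4H-chromen-4-one A2 would be heated in an ether solvent with the Fischer carbene complex pentacarbonyl[(Z)-3-(benzyloxy)-1,2-dimethoxyprop-2-en-1-ylidene]chromium A3 , that is (CO)5Cr=C(OMe)C(OMe)=CHOBn. Alkyne insertion, insertion of a carbonyl ligand and electrocyclisation would give 2-[3-(benzyloxy)-2-hydroxy-4,5-dimethoxyphenyl]-5,6,7-trimethoxy-4H-chromen-4-one A1 .
- Merits: every oxygen of ring B is placed by construction, and O2' (free) and O3' (benzyl) emerge differentiated. In this respect the road is better than the chosen plan, whose ring B regiochemistry rests on directing effects in steps 1 and 3.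
- Weak points: complex A3 carries donor groups on both alkene carbons, which stabilise the carbene and slow alkyne insertion. Alkyne A2 is electron-poor and conjugated to the pyrone, the class that inserts least willingly. The new ring of A1 is a 4-methoxyphenol (O2' para to O5') and is prone to quinone formation during oxidative removal of chromium.
- After the key step, product A1 still needs O2' methylation, debenzylation and a selective cleavage of the 5-methyl ether, and both A2 and A3 take several steps to make.
- Comparison: the chosen plan is shorter, uses no stoichiometric chromium, and introduces O5 as a hydroxyl with no demethylation.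

Alternative 2: oxidative C2–H arylation of a chromone. The cut is the single bond C2–C1'. Forward, 5,6,7-trimethoxy-4H-chromen-4-one A5 and [3-(benzyloxy)-2,4,5-trimethoxyphenyl]boronic acid A6 would couple under Pd(O2CCF3)2 (divalent palladium) with a quinone or dioxygen as terminal oxidant. The product would be 2-[3-(benzyloxy)-2,4,5-trimethoxyphenyl]-5,6,7-trimethoxy-4H-chromen-4-one A4 .
- Merits: this is the most convergent road and the better one for making analogues, since either half can be varied independently and no ring is closed. The chosen plan is linear and cannot match that.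
- Weak points: boronic acid A6 is electron-rich and ortho-substituted, so it is prone to protodeboronation and homocoupling in an acidic oxidative medium. Arylation of a chromone such as A5 by this mechanism can stop at the flavanone stage and need re-oxidation.
- Boronic acid A6 poses the same ring B regiochemical problem as aldehyde 6, and in addition needs a protecting-group exchange and a carbon–boron bond. Chromone A5 is not a catalogue compound and already carries the 5-methoxy group, so product A4 must still lose that methyl ether selectively.
- Comparison: the chosen plan makes the C2–C3 bond by a condensation that is insensitive to these effects and avoids any demethylation.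

Alternative 3: Claisen–Dieckmann annulation of ring A onto a pyranone. The cut removes C7–C8 and C5–C6. Forward, the lateral anion of methyl 6-[3-(benzyloxy)-2,4,5-trimethoxyphenyl]-2-methyl-4-oxo-4H-pyran-3-carboxylate A8 would be acylated by methyl 2-methoxyacetate A9 . The enolate at the methoxy-bearing carbon of the new ketone would then close onto the ester, and enolisation would give 2-[3-(benzyloxy)-2,4,5-trimethoxyphenyl]-5,7-dihydroxy-6-methoxy-4H-chromen-4-one A7 .
- Merits: ring A is delivered with 5-OH free, 6-OMe in place and a 7-OH that can be methylated selectively, because the 5-OH is chelated. Ester A9 is a cheap reagent. The O5/O7 differentiation in product A7 is at least as secure as in the chosen plan and needs neither C–H oxidation nor ether cleavage.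
- Weak points: after the first acylation the most acidic site is the doubly activated C8 methylene, not the α-methoxy carbon that must attack. Closure therefore needs a polyanion, and the electrophile is a hindered ester on a base-sensitive pyranone. Pyranone A8 takes several steps to make, and product A7 still needs benzyl removal and 7-O-methylation.
- Comparison: the chosen plan buys ring A and uses only reaction types established on flavones.

Key step: step 7

Remark on the chemistry: the phenol freed from 6 by KOH in step 4 is assumed to condense as its phenoxide 8 without isolation; 1 and 7 are catalogue compounds.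

## Route

Step 1
Reactants: 1 1,2,4-trimethoxybenzene
Product: 4 2,3,6-trimethoxyphenol, via 2,3,6-trimethoxyphenyllithium 2 (not isolated), via dimethyl (2,3,6-trimethoxyphenyl)boronate 3 (not isolated)
Conditions: n-BuLi, TMEDA, THF, 0 °C to rt; B(OMe)3, −78 °C to rt; AcOH, 30% aq. H2O2, 0 °C to rt
Reagents that add atoms: hydrogen peroxide, OO
Why: Directed ortho-metalation: C3–H of 1 lies between two methoxy groups and should be lithiated selectively; borylation and peroxide-induced aryl 1,2-shift (boronate oxidation) turn C–Li into C–OH.

Step 2
Reactants: 4 2,3,6-trimethoxyphenol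
Product: 5 2,3,6-trimethoxyphenyl acetate
Conditions: Ac2O, pyridine, DMAP (cat.), CH2Cl2, rt
Reagents that add atoms: acetic anhydride, CC(=O)OC(C)=O
Why: DMAP-catalysed O-acetylation of a hindered phenol; the ester turns the strongest donor of the ring into a weak one so that the methoxy groups steer the next substitution.

Step 3
Reactants: 5 2,3,6-trimethoxyphenyl acetate
Product: 6 3-formyl-2,5,6-trimethoxyphenyl acetate
Conditions: Cl2CHOMe, TiCl4, CH2Cl2, −10 to 0 °C; then ice/aq. HCl
Reagents that add atoms: dichloromethyl methyl ether, COC(Cl)Cl (formyl carbon); water, O (carbonyl oxygen on hydrolytic work-up)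
Why: Rieche formylation (electrophilic aromatic substitution); C5 of 5 is ortho to 6-OMe and para to 2-OMe, whereas C4 has one ortho methoxy group and only the weakly donating acetoxy group para, the same acetate-controlled switch of site known for guaiacol-type acetates.

Step 4
Reactants: 6 3-formyl-2,5,6-trimethoxyphenyl acetate; 7 1-(2-hydroxy-4,5-dimethoxyphenyl)ethan-1-one
Product: 9 (E)-1-(2-hydroxy-4,5-dimethoxyphenyl)-3-(3-hydroxy-2,4,5-trimethoxyphenyl)prop-2-en-1-one, via 3-hydroxy-2,4,5-trimethoxybenzaldehyde 8 (not isolated)
Conditions: KOH (aq., excess), EtOH, rt; then aq. HCl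
Reagents that add atoms: none
Why: Claisen–Schmidt condensation; KOH first cleaves the aryl acetate to phenoxide 8, whose oxygen is meta to the formyl group and does not deactivate it by resonance, and aldol addition of the enolate of 7 followed by E1cB dehydration should give the (E)-enone.

Step 5
Reactants: 9 (E)-1-(2-hydroxy-4,5-dimethoxyphenyl)-3-(3-hydroxy-2,4,5-trimethoxyphenyl)prop-2-en-1-one
Product: 10 2-(3-hydroxy-2,4,5-trimethoxyphenyl)-6,7-dimethoxy-4H-chromen-4-one
Conditions: I2 (cat.), DMSO, 130 °C; then aq. Na2S2O3
Reagents that add atoms: none
Why: Iodine-catalysed oxidative cyclisation of a 2'-hydroxychalcone (oxa-Michael closure, α-iodination, loss of HI, DMSO reoxidises HI); a standard flavone synthesis that tolerates methyl ethers and phenols, and with only catalytic iodine present ring iodination should stay minor.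

Step 6
Reactants: 10 2-(3-hydroxy-2,4,5-trimethoxyphenyl)-6,7-dimethoxy-4H-chromen-4-one
Product: 11 3-(6,7-dimethoxy-4-oxo-4H-chromen-2-yl)-2,5,6-trimethoxyphenyl acetate
Conditions: Ac2O, pyridine, DMAP (cat.), CH2Cl2, rt
Reagents that add atoms: acetic anhydride, CC(=O)OC(C)=O
Why: O-acetylation of the only hydroxyl; the ester lowers the electron density of ring B, keeps the phenol away from the iodine oxidant of step 7 and, having methoxy groups at both ortho positions, cannot act as a second directing group.

Step 7
Reactants: 11 3-(6,7-dimethoxy-4-oxo-4H-chromen-2-yl)-2,5,6-trimethoxyphenyl acetate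
Product: 13 3-(5-hydroxy-6,7-dimethoxy-4-oxo-4H-chromen-2-yl)-2,5,6-trimethoxyphenyl acetate, via flavone C5 trifluoroacetate 12 (not isolated)
Conditions: [RuCl2(p-cymene)]2 (cat.), PhI(O2CCF3)2, CF3CO2H/(CF3CO)2O, 80 °C; then aq. Na2S2O3/NaHCO3
Reagents that add atoms: [bis(trifluoroacetoxy)iodo]benzene, O=C(O[I](OC(=O)C(F)(F)F)c1ccccc1)C(F)(F)F (its trifluoroacetate supplies the C5 oxygen); trifluoroacetic acid, OC(=O)C(F)(F)F (exchanges with that trifluoroacetate)
Why: Ruthenium-catalysed ketone-directed ortho C–H oxygenation, the reaction type already established for C5 hydroxylation of flavones and chromones. In CF3CO2H, [RuCl2(p-cymene)]2 becomes a trifluoroacetate complex of divalent ruthenium that binds the C4 carbonyl oxygen of 11 and cleaves the peri C5–H bond by carboxylate-assisted metalation, giving a five-membered ruthenacycle (Ru, C5, C4a, C4, O). PhI(O2CCF3)2 oxidises this to tetravalent ruthenium, and C–O reductive elimination releases aryl trifluoroacetate 12 and returns divalent ruthenium; (CF3CO)2O keeps the medium anhydrous so that the oxidant meets the ester and not a free phenol. The reducing, mildly basic work-up first destroys residual trivalent iodine and then hydrolyses the labile trifluoroacetate, while the less electrophilic acetate on ring B should remain. No ring is closed in the product (the metallacycle is transient) and no stereocentre is formed. The selectivity needed is positional: C5 is the only C–H bond the C4 oxygen can reach through a five-membered metallacycle (C3 would need a four-membered one; C8 and C6' are out of reach), and the ring B acetate has no ortho C–H. Chemoselectivity against one-electron oxidation of the electron-rich rings rests on protonation of the pyrone carbonyl in CF3CO2H, which makes the benzopyrylium-like core and the attached ring B electron-poor, and on the acetate at O3'. The flanking 6-methoxy group is small and electron-releasing, so it should slow but not prevent metalation at C5.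

Step 8
Reactants: 13 3-(5-hydroxy-6,7-dimethoxy-4-oxo-4H-chromen-2-yl)-2,5,6-trimethoxyphenyl acetate
Product: 14 psiadiarabicin (5-hydroxy-2-(3-hydroxy-2,4,5-trimethoxyphenyl)-6,7-dimethoxy-4H-chromen-4-one)
Conditions: K2CO3, MeOH, 0 °C to rt; then dil. HCl
Reagents that add atoms: none
Why: Base-catalysed transesterification (methanolysis) of an aryl acetate; methyl ethers, the chelated 5-OH and the γ-pyrone should be inert to K2CO3 in methanol at or below room temperature.

## Compound list

1 | 1,2,4-trimethoxybenzene | COc1ccc(OC)c(OC)c1 | starting material
2 | 2,3,6-trimethoxyphenyllithium | [Li]c1c(OC)ccc(OC)c1OC | intermediate (not isolated)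
3 | dimethyl (2,3,6-trimethoxyphenyl)boronate | COB(OC)c1c(OC)ccc(OC)c1OC | intermediate (not isolated)
4 | 2,3,6-trimethoxyphenol | COc1ccc(OC)c(OC)c1O | intermediate
5 | 2,3,6-trimethoxyphenyl acetate | CC(=O)Oc1c(OC)ccc(OC)c1OC | intermediate
6 | 3-formyl-2,5,6-trimethoxyphenyl acetate (3-acetoxy-2,4,5-trimethoxybenzaldehyde) | CC(=O)Oc1c(OC)c(C=O)cc(OC)c1OC | intermediate
7 | 1-(2-hydroxy-4,5-dimethoxyphenyl)ethan-1-one | CC(=O)c1cc(OC)c(OC)cc1O | starting material
8 | 3-hydroxy-2,4,5-trimethoxybenzaldehyde (formed as its potassium phenoxide) | COc1cc(C=O)c(OC)c(O)c1OC | intermediate (not isolated)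
9 | (E)-1-(2-hydroxy-4,5-dimethoxyphenyl)-3-(3-hydroxy-2,4,5-trimethoxyphenyl)prop-2-en-1-one | COc1cc(/C=C/C(=O)c2cc(OC)c(OC)cc2O)c(OC)c(O)c1OC | intermediate
10 | 2-(3-hydroxy-2,4,5-trimethoxyphenyl)-6,7-dimethoxy-4H-chromen-4-one | COc1cc(-c2cc(=O)c3cc(OC)c(OC)cc3o2)c(OC)c(O)c1OC | intermediate
11 | 3-(6,7-dimethoxy-4-oxo-4H-chromen-2-yl)-2,5,6-trimethoxyphenyl acetate | CC(=O)Oc1c(OC)c(OC)cc(-c2cc(=O)c3cc(OC)c(OC)cc3o2)c1OC | intermediate
12 | 2-(3-acetoxy-2,4,5-trimethoxyphenyl)-6,7-dimethoxy-4-oxo-4H-chromen-5-yl 2,2,2-trifluoroacetate | CC(=O)Oc1c(OC)c(OC)cc(-c2cc(=O)c3c(OC(=O)C(F)(F)F)c(OC)c(OC)cc3o2)c1OC | intermediate (not isolated)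
13 | 3-(5-hydroxy-6,7-dimethoxy-4-oxo-4H-chromen-2-yl)-2,5,6-trimethoxyphenyl acetate | CC(=O)Oc1c(OC)c(OC)cc(-c2cc(=O)c3c(O)c(OC)c(OC)cc3o2)c1OC | intermediate
14 | psiadiarabicin (5-hydroxy-2-(3-hydroxy-2,4,5-trimethoxyphenyl)-6,7-dimethoxy-4H-chromen-4-one) | COc1cc(-c2cc(=O)c3c(O)c(OC)c(OC)cc3o2)c(OC)c(O)c1OC | target

## Step count and least certain steps

Total steps: 8. Longest linear sequence: 8 steps (1 to 14); ketone 7 enters at step 4.

**Step 7 (key step).** The most likely failure is one-electron oxidation of the electron-rich rings by the trivalent iodine reagent, above all at the para-related 2'/5'-methoxy pair of ring B, leading to oxidative degradation. Metalation at C5 may also stall because the position is flanked by the 6-methoxy group, and partial acyl exchange at the ring B ester may occur in the anhydride medium. The last is harmless, since step 8 removes the acyl group in any case.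

The fallback gives up the C–H oxidation and carries O5 as a methyl ether; it sets out from 6 and returns at 13. Aldehyde 6 would be condensed (KOH, EtOH, rt) with the catalogue ketone 1-(6-hydroxy-2,3,4-trimethoxyphenyl)ethan-1-one F1 to give (E)-1-(6-hydroxy-2,3,4-trimethoxyphenyl)-3-(3-hydroxy-2,4,5-trimethoxyphenyl)prop-2-en-1-one F2 , the acetate of 6 being lost to KOH as in step 4. This chalcone would be cyclised with catalytic I2 in DMSO to 2-(3-hydroxy-2,4,5-trimethoxyphenyl)-5,6,7-trimethoxy-4H-chromen-4-one F3 , which would be acetylated to 2,5,6-trimethoxy-3-(5,6,7-trimethoxy-4-oxo-4H-chromen-2-yl)phenyl acetate F4 . Treatment of this acetate with BCl3 in CH2Cl2 at −78 to 0 °C would cleave the peri 5-methyl ether through its chelate with the C4 carbonyl and give 13. The price is the methoxy-against-methoxy competition that the main route avoids.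

**Step 3.** Formylation may occur in part at the wrong ring carbon (C4, para to the acetoxy group), because the 2-methoxy group that should direct to C5 is twisted out of conjugation by its two neighbours. The Lewis acid may also loosen or shift the acetyl group.

The fallback blocks the wrong position; it sets out from 4 and returns at 6. Phenol 4 would be brominated para to the hydroxyl (NBS, MeCN, 0 °C) to 4-bromo-2,3,6-trimethoxyphenol F5 , and this would be acetylated to 4-bromo-2,3,6-trimethoxyphenyl acetate F6 . Rieche formylation at the one remaining C–H would give 4-bromo-3-formyl-2,5,6-trimethoxyphenyl acetate F7 . The bromine would then be removed by transfer hydrodehalogenation (Pd(OAc)2, PPh3, HCO2Na, DMF, 80 °C), which should spare the aldehyde and the ester and give 6.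

**Step 5.** The free ring B phenol has an open para position, so electrophilic iodination or oxidative degradation of that ring at 130 °C may compete. The dehydrogenation may also stop at the flavanone stage.

The fallback separates ring closure from dehydrogenation and masks the phenol between the two; it sets out from 9 and returns at 11, bypassing 10 and step 6. Chalcone 9 would be closed by oxa-Michael addition (NaOAc, EtOH, reflux) to racemic 2-(3-hydroxy-2,4,5-trimethoxyphenyl)-6,7-dimethoxychroman-4-one F8 , which would be acetylated to racemic 3-(6,7-dimethoxy-4-oxochroman-2-yl)-2,5,6-trimethoxyphenyl acetate F9 . Dehydrogenation of this flavanone acetate with DDQ in dioxane at reflux would give 11; the single stereocentre of the two flavanones is destroyed in this step.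

## Further compounds

F1 | step 7 | 1-(6-hydroxy-2,3,4-trimethoxyphenyl)ethan-1-one | CC(=O)c1c(O)cc(OC)c(OC)c1OC
F2 | step 7 | (E)-1-(6-hydroxy-2,3,4-trimethoxyphenyl)-3-(3-hydroxy-2,4,5-trimethoxyphenyl)prop-2-en-1-one | COc1cc(/C=C/C(=O)c2c(O)cc(OC)c(OC)c2OC)c(OC)c(O)c1OC
F3 | step 7 | 2-(3-hydroxy-2,4,5-trimethoxyphenyl)-5,6,7-trimethoxy-4H-chromen-4-one | COc1cc(-c2cc(=O)c3c(OC)c(OC)c(OC)cc3o2)c(OC)c(O)c1OC
F4 | step 7 | 2,5,6-trimethoxy-3-(5,6,7-trimethoxy-4-oxo-4H-chromen-2-yl)phenyl acetate | CC(=O)Oc1c(OC)c(OC)cc(-c2cc(=O)c3c(OC)c(OC)c(OC)cc3o2)c1OC
F5 | step 3 | 4-bromo-2,3,6-trimethoxyphenol | COc1cc(Br)c(OC)c(OC)c1O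
F6 | step 3 | 4-bromo-2,3,6-trimethoxyphenyl acetate | CC(=O)Oc1c(OC)cc(Br)c(OC)c1OC
F7 | step 3 | 4-bromo-3-formyl-2,5,6-trimethoxyphenyl acetate | CC(=O)Oc1c(OC)c(C=O)c(Br)c(OC)c1OC
F8 | step 5 | rac-2-(3-hydroxy-2,4,5-trimethoxyphenyl)-6,7-dimethoxychroman-4-one (racemic) | COc1cc(C2CC(=O)c3cc(OC)c(OC)cc3O2)c(OC)c(O)c1OC
F9 | step 5 | rac-3-(6,7-dimethoxy-4-oxochroman-2-yl)-2,5,6-trimethoxyphenyl acetate (racemic) | CC(=O)Oc1c(OC)c(OC)cc(C2CC(=O)c3cc(OC)c(OC)cc3O2)c1OC
A1 | alternative 1 | 2-[3-(benzyloxy)-2-hydroxy-4,5-dimethoxyphenyl]-5,6,7-trimethoxy-4H-chromen-4-one | COc1cc2oc(-c3cc(OC)c(OC)c(OCc4ccccc4)c3O)cc(=O)c2c(OC)c1OC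
A2 | alternative 1 | 2-ethynyl-5,6,7-trimethoxy-4H-chromen-4-one | C#Cc1cc(=O)c2c(OC)c(OC)c(OC)cc2o1
A3 | alternative 1 | pentacarbonyl[(Z)-3-(benzyloxy)-1,2-dimethoxyprop-2-en-1-ylidene]chromium | COC(=[Cr](=C=O)(=C=O)(=C=O)(=C=O)=C=O)/C(OC)=C/OCc1ccccc1
A4 | alternative 2 | 2-[3-(benzyloxy)-2,4,5-trimethoxyphenyl]-5,6,7-trimethoxy-4H-chromen-4-one | COc1cc2oc(-c3cc(OC)c(OC)c(OCc4ccccc4)c3OC)cc(=O)c2c(OC)c1OC
A5 | alternative 2 | 5,6,7-trimethoxy-4H-chromen-4-one | COc1cc2occc(=O)c2c(OC)c1OC
A6 | alternative 2 | [3-(benzyloxy)-2,4,5-trimethoxyphenyl]boronic acid | COc1cc(B(O)O)c(OC)c(OCc2ccccc2)c1OC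
A7 | alternative 3 | 2-[3-(benzyloxy)-2,4,5-trimethoxyphenyl]-5,7-dihydroxy-6-methoxy-4H-chromen-4-one | COc1c(O)cc2oc(-c3cc(OC)c(OC)c(OCc4ccccc4)c3OC)cc(=O)c2c1O
A8 | alternative 3 | methyl 6-[3-(benzyloxy)-2,4,5-trimethoxyphenyl]-2-methyl-4-oxo-4H-pyran-3-carboxylate | COC(=O)c1c(C)oc(-c2cc(OC)c(OC)c(OCc3ccccc3)c2OC)cc1=O
A9 | alternative 3 | methyl 2-methoxyacetate | COCC(=O)OC
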